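**Strategy.** The plan assembles the resorcinol ring C last, from an acyclic alkyne. In the target, C1' (carrying the diaryl ketone) and C6' (carrying the CH2 of the pyranone) are neighbours and face the 1,3-dioxygenated unit C2'(O)–C3'–C4'(O)–C5'. These two carbons are taken as the alkyne carbons of an ynone, and the four-carbon unit as a 1,1-dimethoxy-3-silyloxybutadiene. One Diels–Alder/aromatisation forms C1'–C2' and C5'–C6', closes ring C with the correct oxygen pattern and delivers the congested benzophenone without any acylation. The precursor is the fully O-methylated naphthyl ynone carrying the CH2-linked 4-methoxypyranone. Oxidation to the naphthoquinone and one global demethylation finish the synthesis.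

Key step: step 11

Assumption: silyloxy dienes 5 and 17 are taken as purchasable reagents; atom labels follow the target (naphthoquinone C1–C8a in rings A and B, resorcinol ring C C1'–C6' with the ketone on C1', pyranone ring D).

**Step 1**
Reactants: 1 2-methoxyhydroquinone; 2 acetic acid
Product: 3 1-(2,5-dihydroxy-4-methoxyphenyl)ethan-1-one
Conditions: BF3·OEt2 (as medium), 90 °C; aq. work-up
Reagents that add atoms: none
Why: Friedel–Crafts acylation of the electron-rich hydroquinone should go para to the methoxy group and ortho to a hydroxyl, giving the chelated ortho-hydroxyacetophenone that places the future C1 and its methyl group on the future C8a.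

**Step 2**
Reactants: 3 1-(2,5-dihydroxy-4-methoxyphenyl)ethan-1-one
Product: 4 2-acetyl-5-methoxy-1,4-benzoquinone
Conditions: Ag2O, MgSO4, CH2Cl2, rt, dark
Reagents that add atoms: none
Why: Oxidation of a hydroquinone to its quinone by Ag2O under anhydrous conditions is the standard entry to acylquinones, and the drying agent keeps water away from the electrophilic product.

**Step 3**
Reactants: 4 2-acetyl-5-methoxy-1,4-benzoquinone; 5 1-methoxy-1,3-bis(trimethylsilyloxy)buta-1,3-diene
Product: 7 methyl 3,5,8-trihydroxy-6-methoxy-1-methylnaphthalene-2-carboxylate, via hydroquinone keto ester 6 (not isolated)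
Conditions: CH2Cl2, −78 → 0 °C; then NaOMe, degassed MeOH, 0 °C → rt, argon; aq. HCl
Reagents that add atoms: none
Why: Vinylogous Mukaiyama–Michael addition of the terminal CH2 of the bis-silyl dienol ether to C3 of the acylquinone (activated by both the ring carbonyl and the acetyl group), methanolysis of the silyl groups and base-mediated intramolecular Knoevenagel–aldol condensation of the β-keto ester onto the acetyl carbonyl amount to a formal [3+3] benzannulation that should fix C1–Me, C2–CO2Me and C3–OH of ring B without ambiguity.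

**Step 4**
Reactants: 7 methyl 3,5,8-trihydroxy-6-methoxy-1-methylnaphthalene-2-carboxylate
Product: 8 methyl 3,5,6,8-tetramethoxy-1-methylnaphthalene-2-carboxylate
Conditions: MeI, K2CO3, DMF, rt → 40 °C, argon
Reagents that add atoms: iodomethane, CI
Why: Williamson O-methylation of the three phenols in a polar aprotic solvent is reliable and at once removes the air-sensitive naphthohydroquinone.

**Step 5**
Reactants: 8 methyl 3,5,6,8-tetramethoxy-1-methylnaphthalene-2-carboxylate
Product: 9 (3,5,6,8-tetramethoxy-1-methylnaphthalen-2-yl)methanol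
Conditions: LiAlH4, THF, 0 °C → rt
Reagents that add atoms: none
Why: Hydride reduction of the ester to the primary alcohol should proceed despite the two flanking substituents because the aluminohydride is small.

**Step 6**
Reactants: 9 (3,5,6,8-tetramethoxy-1-methylnaphthalen-2-yl)methanol
Product: 10 3,5,6,8-tetramethoxy-1-methylnaphthalene-2-carbaldehyde
Conditions: MnO2, CH2Cl2, rt
Reagents that add atoms: none
Why: Activated MnO2 oxidises benzylic alcohols selectively to aldehydes without over-oxidation and leaves the electron-rich naphthalene untouched.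

**Step 7**
Reactants: 10 3,5,6,8-tetramethoxy-1-methylnaphthalene-2-carbaldehyde; 11 ethynylmagnesium bromide (HC≡CMgBr)
Product: 12 1-(3,5,6,8-tetramethoxy-1-methylnaphthalen-2-yl)prop-2-yn-1-ol (racemic)
Conditions: THF, 0 °C → rt; sat. aq. NH4Cl
Reagents that add atoms: none
Why: Grignard addition of the slim sp-hybridised nucleophile to the hindered aldehyde should give the secondary propargylic alcohol as a racemate, which is of no consequence because step 10 removes the stereocentre.

**Step 8**
Reactants: 13 4-methoxy-6-methyl-2H-pyran-2-one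
Product: 14 6-(bromomethyl)-4-methoxy-2H-pyran-2-one
Conditions: NBS, AIBN (cat.), PhCF3, 85 °C
Reagents that add atoms: N-bromosuccinimide, O=C1CCC(=O)N1Br
Why: Wohl–Ziegler radical bromination should take place at the C6 methyl group, whose radical is allylic and stabilised by the ring oxygen, while radical conditions suppress ionic bromination at C3.

**Step 9**
Reactants: 12 1-(3,5,6,8-tetramethoxy-1-methylnaphthalen-2-yl)prop-2-yn-1-ol; 14 6-(bromomethyl)-4-methoxy-2H-pyran-2-one
Product: 15 6-[4-hydroxy-4-(3,5,6,8-tetramethoxy-1-methylnaphthalen-2-yl)but-2-yn-1-yl]-4-methoxy-2H-pyran-2-one (racemic)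
Conditions: CuI (20 mol %), NaI (20 mol %), K2CO3, DMF, rt
Reagents that add atoms: none
Why: Copper-catalysed coupling of a terminal alkyne with an allylic-type bromide (SN2 attack of the monovalent copper acetylide at CH2) runs under mild carbonate conditions that tolerate the free secondary alcohol and are too weak to isomerise the skipped product.

**Step 10**
Reactants: 15 6-[4-hydroxy-4-(3,5,6,8-tetramethoxy-1-methylnaphthalen-2-yl)but-2-yn-1-yl]-4-methoxy-2H-pyran-2-one
Product: 16 4-methoxy-6-[4-oxo-4-(3,5,6,8-tetramethoxy-1-methylnaphthalen-2-yl)but-2-yn-1-yl]-2H-pyran-2-one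
Conditions: Dess–Martin periodinane, CH2Cl2, 0 °C
Reagents that add atoms: none
Why: Hypervalent-iodine oxidation of the benzylic, propargylic alcohol to the ynone is fast at low temperature and non-basic, so the now strongly acidic CH2 between alkyne and pyranone should not isomerise to the allene.

**Step 11**
Reactants: 16 4-methoxy-6-[4-oxo-4-(3,5,6,8-tetramethoxy-1-methylnaphthalen-2-yl)but-2-yn-1-yl]-2H-pyran-2-one; 17 1,1-dimethoxy-3-(trimethylsilyloxy)buta-1,3-diene
Product: 20 6-{[5-hydroxy-3-methoxy-2-(3,5,6,8-tetramethoxy-1-methyl-2-naphthoyl)phenyl]methyl}-4-methoxy-2H-pyran-2-one, via cyclohexa-1,4-diene cycloadduct 18 (not isolated), via aryl trimethylsilyl ether 19 (not isolated)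
Conditions: 17 (3 equiv), toluene, 90 °C, sealed tube, argon; then 0.1 M HCl, THF, 0 °C
Reagents that add atoms: none
Why: The electron-poor alkyne of ynone 16 and the electron-rich ketene-acetal diene 17 should combine in a thermal [4+2] cycloaddition (concerted but asynchronous, or Michael addition followed by ring closure of the allenolate α-carbon onto the dimethoxycarbenium carbon) to give cyclohexa-1,4-diene 18, which aromatises by 1,4-elimination of methanol to silyl ether 19, and dilute acid then frees the C4' phenol. The closest known reaction type is the resorcinol monoether synthesis from acetylenic ketones or esters and 1,1-dialkoxy-3-silyloxybutadienes. The six-membered ring C is closed by intermolecular [4+2] annulation that forms C1'–C2' and C5'–C6', and no stereocentre is created because aromatisation leaves the ring planar. The selectivity needed is regiochemical and is secured by polarity matching: the nucleophilic CH2 terminus of the diene bonds to the electrophilic β-carbon of the ynone (future C6') and the acetal carbon to the α-carbon (future C1'), which puts OMe on C2' and OH on C4'. The congested benzophenone with four ortho substituents needs no acylation event, since its carbonyl is carried in from the ynone, which is unencumbered on its alkyne side. Neutral, base-free conditions are chosen so that the acidic CH2 between alkyne and pyranone does not slip to the allene before the cycloaddition.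

**Step 12**
Reactants: 20 6-{[5-hydroxy-3-methoxy-2-(3,5,6,8-tetramethoxy-1-methyl-2-naphthoyl)phenyl]methyl}-4-methoxy-2H-pyran-2-one
Product: 21 6-{[2-(3,6-dimethoxy-1-methyl-5,8-dioxo-5,8-dihydronaphthalene-2-carbonyl)-5-hydroxy-3-methoxyphenyl]methyl}-4-methoxy-2H-pyran-2-one
Conditions: (NH4)2Ce(NO3)6, MeCN/H2O, 0 °C
Reagents that add atoms: water, O
Why: Oxidative demethylation by tetravalent cerium should attack the most electron-rich ring, the 5,6,8-trimethoxy ring A, at its para-disposed C5 and C8 methoxy groups to give the 6-methoxy-5,8-quinone, whereas ring B, the acyl-deactivated phenol ring C and the pyranone lack a para-dioxygen pattern.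

**Step 13**
Reactants: 21 6-{[2-(3,6-dimethoxy-1-methyl-5,8-dioxo-5,8-dihydronaphthalene-2-carbonyl)-5-hydroxy-3-methoxyphenyl]methyl}-4-methoxy-2H-pyran-2-one
Product: 22 6-{[3,5-dihydroxy-2-(3,6-dihydroxy-1-methyl-5,8-dioxo-5,8-dihydronaphthalene-2-carbonyl)phenyl]methyl}-4-hydroxy-2H-pyran-2-one
Conditions: BBr3 (excess), CH2Cl2, −78 °C → rt; then H2O
Reagents that add atoms: none
Why: Lewis-acid ether cleavage by BBr3 should remove all four remaining O-methyl groups, the two aryl ethers ortho to the ketone being assisted by chelation and the quinone and pyranone methyl groups reacting as vinylogous esters, and hydrolysis of the borates releases the target.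

**Compound list**

1 | 2-methoxyhydroquinone (2-methoxybenzene-1,4-diol) | COc1cc(O)ccc1O | starting material
2 | acetic acid | CC(=O)O | starting material
3 | 1-(2,5-dihydroxy-4-methoxyphenyl)ethan-1-one | CC(=O)c1cc(O)c(OC)cc1O | intermediate
4 | 2-acetyl-5-methoxy-1,4-benzoquinone | CC(=O)C1=CC(=O)C(OC)=CC1=O | intermediate
5 | 1-methoxy-1,3-bis(trimethylsilyloxy)buta-1,3-diene (geometry at C1=C2 immaterial) | COC(O[Si](C)(C)C)=CC(=C)O[Si](C)(C)C | starting material
6 | methyl 4-(2-acetyl-3,6-dihydroxy-5-methoxyphenyl)-3-oxobutanoate | COC(=O)CC(=O)Cc1c(O)c(OC)cc(O)c1C(C)=O | intermediate (not isolated)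
7 | methyl 3,5,8-trihydroxy-6-methoxy-1-methylnaphthalene-2-carboxylate | COC(=O)c1c(C)c2c(O)cc(OC)c(O)c2cc1O | intermediate
8 | methyl 3,5,6,8-tetramethoxy-1-methylnaphthalene-2-carboxylate | COC(=O)c1c(C)c2c(OC)cc(OC)c(OC)c2cc1OC | intermediate
9 | (3,5,6,8-tetramethoxy-1-methylnaphthalen-2-yl)methanol | OCc1c(C)c2c(OC)cc(OC)c(OC)c2cc1OC | intermediate
10 | 3,5,6,8-tetramethoxy-1-methylnaphthalene-2-carbaldehyde | O=Cc1c(C)c2c(OC)cc(OC)c(OC)c2cc1OC | intermediate
11 | ethynylmagnesium bromide | C#C[Mg]Br | starting material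
12 | 1-(3,5,6,8-tetramethoxy-1-methylnaphthalen-2-yl)prop-2-yn-1-ol (racemic) | C#CC(O)c1c(C)c2c(OC)cc(OC)c(OC)c2cc1OC | intermediate
13 | 4-methoxy-6-methyl-2H-pyran-2-one | COc1cc(C)oc(=O)c1 | starting material
14 | 6-(bromomethyl)-4-methoxy-2H-pyran-2-one | COc1cc(CBr)oc(=O)c1 | intermediate
15 | 6-[4-hydroxy-4-(3,5,6,8-tetramethoxy-1-methylnaphthalen-2-yl)but-2-yn-1-yl]-4-methoxy-2H-pyran-2-one (racemic) | COc1cc(CC#CC(O)c2c(C)c3c(OC)cc(OC)c(OC)c3cc2OC)oc(=O)c1 | intermediate
16 | 4-methoxy-6-[4-oxo-4-(3,5,6,8-tetramethoxy-1-methylnaphthalen-2-yl)but-2-yn-1-yl]-2H-pyran-2-one | COc1cc(CC#CC(=O)c2c(C)c3c(OC)cc(OC)c(OC)c3cc2OC)oc(=O)c1 | intermediate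
17 | 1,1-dimethoxy-3-(trimethylsilyloxy)buta-1,3-diene | COC(OC)=CC(=C)O[Si](C)(C)C | starting material
18 | 6-{[3,3-dimethoxy-2-(3,5,6,8-tetramethoxy-1-methyl-2-naphthoyl)-5-(trimethylsilyloxy)cyclohexa-1,4-dien-1-yl]methyl}-4-methoxy-2H-pyran-2-one | COc1cc(CC2=C(C(=O)c3c(C)c4c(OC)cc(OC)c(OC)c4cc3OC)C(OC)(OC)C=C(O[Si](C)(C)C)C2)oc(=O)c1 | intermediate (not isolated)
19 | 4-methoxy-6-{[3-methoxy-2-(3,5,6,8-tetramethoxy-1-methyl-2-naphthoyl)-5-(trimethylsilyloxy)phenyl]methyl}-2H-pyran-2-one | COc1cc(Cc2cc(O[Si](C)(C)C)cc(OC)c2C(=O)c2c(C)c3c(OC)cc(OC)c(OC)c3cc2OC)oc(=O)c1 | intermediate (not isolated)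
20 | 6-{[5-hydroxy-3-methoxy-2-(3,5,6,8-tetramethoxy-1-methyl-2-naphthoyl)phenyl]methyl}-4-methoxy-2H-pyran-2-one | COc1cc(Cc2cc(O)cc(OC)c2C(=O)c2c(C)c3c(OC)cc(OC)c(OC)c3cc2OC)oc(=O)c1 | intermediate
21 | 6-{[2-(3,6-dimethoxy-1-methyl-5,8-dioxo-5,8-dihydronaphthalene-2-carbonyl)-5-hydroxy-3-methoxyphenyl]methyl}-4-methoxy-2H-pyran-2-one | COc1cc(Cc2cc(O)cc(OC)c2C(=O)c2c(C)c3C(=O)C=C(OC)C(=O)c3cc2OC)oc(=O)c1 | intermediate
22 | 6-{[3,5-dihydroxy-2-(3,6-dihydroxy-1-methyl-5,8-dioxo-5,8-dihydronaphthalene-2-carbonyl)phenyl]methyl}-4-hydroxy-2H-pyran-2-one (CNP0141484.0; no stereocentre) | Cc1c(C(=O)c2c(O)cc(O)cc2Cc2cc(O)cc(=O)o2)c(O)cc2c1C(=O)C=C(O)C2=O | target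

**Step count.** Total: 13 steps. Longest linear sequence: 12 steps (steps 1–7 and 9–13; step 8 is a one-step side branch).

**Steps most likely to fail**

Step 11. The skipped ynone may isomerise to its allenyl ketone and oligomerise faster than it is trapped by the diene, or the diene may be lost by protonation before it adds. The fallback forms the diaryl ketone by acylation of a preformed ring C; it sets out from aldehyde 10 (with bromide 14 as partner) and comes back to the route at target 22. Pinnick oxidation of 10 (NaClO2, NaH2PO4, 2-methylbut-2-ene, tBuOH/H2O) should give 3,5,6,8-tetramethoxy-1-methylnaphthalene-2-carboxylic acid F1. Suzuki–Miyaura coupling of 14 with (3,5-dimethoxyphenyl)boronic acid (Pd(PPh3)4 as zerovalent palladium catalyst, K2CO3, toluene/H2O, 80 °C) should give 6-[(3,5-dimethoxyphenyl)methyl]-4-methoxy-2H-pyran-2-one F2. Friedel–Crafts acylation of F2 with the mixed trifluoroacetic anhydride of F1 ((CF3CO)2O, CH2Cl2, 0 °C → rt) is expected between CH2 and OMe, para to the second OMe, to give 6-{[3,5-dimethoxy-2-(3,5,6,8-tetramethoxy-1-methyl-2-naphthoyl)phenyl]methyl}-4-methoxy-2H-pyran-2-one F3. Oxidative demethylation with (NH4)2Ce(NO3)6 should give 6-{[2-(3,6-dimethoxy-1-methyl-5,8-dioxo-5,8-dihydronaphthalene-2-carbonyl)-3,5-dimethoxyphenyl]methyl}-4-methoxy-2H-pyran-2-one F4, and BBr3 cleaves its five methyl ethers to 22.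

Step 3. The bis-silyl dienol ether may add across the quinone double bond as a diene with loss of the angular acetyl group, or the Michael adduct may close through the hydroquinone oxygen to a benzofuran instead of through carbon. The fallback builds the same keto ester on a protected ring; it sets out from quinone 4 and comes back at ester 8. Conjugate allylation of 4 with CH2=CHCH2SnBu3 (BF3·OEt2, CH2Cl2, −78 °C) should give 1-[3,6-dihydroxy-4-methoxy-2-(prop-2-en-1-yl)phenyl]ethan-1-one F5. Methylation (MeI, K2CO3, DMF) gives 1-[3,4,6-trimethoxy-2-(prop-2-en-1-yl)phenyl]ethan-1-one F6. Lemieux–Johnson cleavage (OsO4 cat., NaIO4, 2,6-lutidine, dioxane/H2O) gives 2-(2-acetyl-3,5,6-trimethoxyphenyl)acetaldehyde F7. Roskamp homologation with methyl diazoacetate (SnCl2 cat., CH2Cl2) gives methyl 4-(2-acetyl-3,5,6-trimethoxyphenyl)-3-oxobutanoate F8, in which no free phenol can compete. NaOMe in MeOH then closes ring B by intramolecular Knoevenagel–aldol condensation to methyl 3-hydroxy-5,6,8-trimethoxy-1-methylnaphthalene-2-carboxylate F9, and O-methylation (MeI, K2CO3, DMF) gives 8.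

Step 13. The methoxyquinone and the hydroxyquinone product may not survive the boron halide (addition of HBr across the quinone, boron chelates that resist hydrolysis), so that material is lost during the last cleavage. The fallback reverses the order of deprotection and oxidation; it sets out from 20 and comes back at 22. BBr3 (CH2Cl2, −78 °C → rt) applied to 20, which has no quinone, should give 6-{[3,5-dihydroxy-2-(3,5,6,8-tetrahydroxy-1-methyl-2-naphthoyl)phenyl]methyl}-4-hydroxy-2H-pyran-2-one F10. Exposure of F10 to air in MeOH/aq. NaHCO3 should autoxidise the 5,6,8-trihydroxynaphthalene unit to the 6-hydroxy-5,8-quinone, giving 22.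

**Further compounds**

F1 | step 11 | 3,5,6,8-tetramethoxy-1-methylnaphthalene-2-carboxylic acid | OC(=O)c1c(C)c2c(OC)cc(OC)c(OC)c2cc1OC
F2 | step 11 | 6-[(3,5-dimethoxyphenyl)methyl]-4-methoxy-2H-pyran-2-one | COc1cc(Cc2cc(OC)cc(OC)c2)oc(=O)c1
F3 | step 11 | 6-{[3,5-dimethoxy-2-(3,5,6,8-tetramethoxy-1-methyl-2-naphthoyl)phenyl]methyl}-4-methoxy-2H-pyran-2-one | COc1cc(Cc2cc(OC)cc(OC)c2C(=O)c2c(C)c3c(OC)cc(OC)c(OC)c3cc2OC)oc(=O)c1
F4 | step 11 | 6-{[2-(3,6-dimethoxy-1-methyl-5,8-dioxo-5,8-dihydronaphthalene-2-carbonyl)-3,5-dimethoxyphenyl]methyl}-4-methoxy-2H-pyran-2-one | COc1cc(Cc2cc(OC)cc(OC)c2C(=O)c2c(C)c3C(=O)C=C(OC)C(=O)c3cc2OC)oc(=O)c1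
F5 | step 3 | 1-[3,6-dihydroxy-4-methoxy-2-(prop-2-en-1-yl)phenyl]ethan-1-one | CC(=O)c1c(CC=C)c(O)c(OC)cc1O
F6 | step 3 | 1-[3,4,6-trimethoxy-2-(prop-2-en-1-yl)phenyl]ethan-1-one | CC(=O)c1c(CC=C)c(OC)c(OC)cc1OC
F7 | step 3 | 2-(2-acetyl-3,5,6-trimethoxyphenyl)acetaldehyde | CC(=O)c1c(CC=O)c(OC)c(OC)cc1OC
F8 | step 3 | methyl 4-(2-acetyl-3,5,6-trimethoxyphenyl)-3-oxobutanoate | COC(=O)CC(=O)Cc1c(OC)c(OC)cc(OC)c1C(C)=O
F9 | step 3 | methyl 3-hydroxy-5,6,8-trimethoxy-1-methylnaphthalene-2-carboxylate | COC(=O)c1c(C)c2c(OC)cc(OC)c(OC)c2cc1O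
F10 | step 13 | 6-{[3,5-dihydroxy-2-(3,5,6,8-tetrahydroxy-1-methyl-2-naphthoyl)phenyl]methyl}-4-hydroxy-2H-pyran-2-one | Oc1cc(Cc2cc(O)cc(O)c2C(=O)c2c(C)c3c(O)cc(O)c(O)c3cc2O)oc(=O)c1
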